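1. I start from a leftover: what remains of the incoming ligand once each starting complex has taken up 3, the full exchange, one ligand at a time. The charges and readings are these:

| flask | starting complex | incoming ligand | remark | time |
|---|---|---|---|---|
| teal | 0.067 M | 0.050 M | run made earlier |  |
| grey | 0.20 M | 0.050 M | run made earlier |  |
| alder | 0.10 M | 0.0500 M |  | 8.0 min |
| elm | 0.10 M | 0.0800 M |  | 8.0 min |
| oak | 0.10 M | 0.400 M |  | 8.0 min |

- teal (time / s: complex with three exchanged / %, complex with one exchanged / %): 10.0: 0, 10.4; 20.0: 0, 18.8; 30.0: 0, 24.7; 50.0: 0.3, 31.6; 80.0: 0.2, 36.9; 90.0: 0, 38.9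
- grey (time / s: complex with three exchanged / %, complex with one exchanged / %): 10.0: 0.2, 8.4; 12.0: 0.3, 10.7; 20.0: 0, 13.6; 40.0: 0, 17.8; 60.0: 0.1, 17.8; 90.0: 0, 18.2

(standard deviation of a reading: 0.3 percentage points)

- no earlier run changes the charge of incoming ligand; that part of a forecast is a guess

* how much complex with three exchanged is there at the end, in percent of the starting complex charged: for each flask in turn (alder, elm, oak)

2. Oak holds 4.00 incoming ligand per starting complex charged. I call this the charge ratio. It is 0.500 in alder and 0.800 in elm.

3. Full exchange in oak would leave 25.0% of its incoming ligand. In alder and elm the ratio is lower than 3, so incoming ligand is the limiting reagent for full exchange. It caps complex with three exchanged at 16.7% in alder and 26.7% in elm.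

4. Is one number enough? The grey ratio is 0.250, yet complex with one exchanged reads 18.2% at the last time in grey, lower than that ratio as a percentage. So the ratio gives a ceiling, not an amount. I commit to values far under the caps for alder and elm. For oak, with a ratio above 3, the charge of incoming ligand sets no cap below the whole charge of starting complex, and I commit to no amount.

5. The forecast gives 0.8%, 3.3% and 99%, and says of oak that “conversion is essentially complete”.

6. The flasks give 0.0800%, 0.379% and 18.0%.

    starting complex + incoming ligand ⇌ leaving ligand + complex with one exchanged (K = 39.7, k = 0.264 L mol⁻¹ s⁻¹)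
    complex with one exchanged + incoming ligand ⇌ leaving ligand + complex with two exchanged (K = 0.490, k = 0.121 L mol⁻¹ s⁻¹)
    complex with two exchanged + incoming ligand ⇌ leaving ligand + complex with three exchanged (K = 0.370, k = 0.0329 L mol⁻¹ s⁻¹)
    starting complex + complex with one exchanged → side product A (k = 0.0218 L mol⁻¹ s⁻¹)
    leaving ligand + starting complex → side product B (k = 0.0479 L mol⁻¹ s⁻¹)

7. Oak keeps 60% of its incoming ligand, against the 25.0% of step 3, so with a ratio of 4.00 it has taken up a net 1.60 per starting complex charged. Elm, at ratio 0.800, keeps 12% of its incoming ligand, which is 0.0986 per starting complex charged. This wearing away of incoming ligand is one thing holding elm low: in the elm run with incoming ligand held at its charge, complex with three exchanged reaches 5.74% instead of 0.379%.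

(All runs are simulated with made-up constants; noise was put on by code.)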